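The tetrahydropyran is cut into the two-atom unit O-ring/C-spiro (spiro carbon of 2H-pyrrole ring B) and the four-carbon unit C-Me–CH2–C-bridge–C-pyr of the pyrrolophane (C-Me carries the methyl, C-pyr the ring C pyrrole). The spiro N,O-ketal carbon is a masked lactam carbonyl: as a 2-oxidopyrrole, bipyrrole lactam 20 is nucleophilic at O-ring and, once O-alkylated, at C-spiro. In one flask O-ring displaces the secondary bromide at C-Me with inversion; acid then frees an azafulvenium ion at C-pyr, which C-spiro captures by dearomatising ipso attack. Precursor: macrocyclic bromo methyl ether 17 plus lactam 20; C-Me is bought, C-bridge relayed from it, C-pyr and C-spiro are set in the key event.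

Key step: step 9

Assumption: 4-methoxy-1H,1'H-2,2'-bipyrrole-5-carbaldehyde (18), the usual prodiginine building block, is treated as a purchasable starting material.

Step 1
Reactants: 1 (5S)-5-methyloxolan-2-one [(S)-γ-valerolactone]; 2 3-bromoprop-1-ene (allyl bromide)
Product: 4 (3S,5S)-5-methyl-3-(prop-2-en-1-yl)oxolan-2-one, via lithium enolate 3 (not isolated)
Conditions: LiN(iPr)2, THF, −78 °C; then 2, −78 °C
Reagents that add atoms: none
Why: Alkylation of the lactone lithium enolate; the allyl group should enter anti to the C5 methyl group (1,3-induction), which sets C-bridge trans to the bought stereocentre.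

Step 2
Reactants: 4 (3S,5S)-5-methyl-3-(prop-2-en-1-yl)oxolan-2-one
Product: 5 (2S,4R)-4-bromo-2-(prop-2-en-1-yl)pentanoic acid
Conditions: BBr3, CH2Cl2, −20 °C to rt; then ice/H2O
Reagents that add atoms: boron tribromide, BrB(Br)Br
Why: Lewis-acid-mediated alkyl–oxygen cleavage of the lactone: bromide attacks the activated C5–O bond in SN2 fashion, so C-Me is inverted to the (R)-bromide while the acid for step 5 is released.

Step 3
Reactants: 6 1H-pyrrole; 7 hex-5-enoyl chloride
Product: 9 1-(1H-pyrrol-2-yl)hex-5-en-1-one, via pyrrolylmagnesium bromide 8 (not isolated)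
Conditions: EtMgBr, Et2O, 0 °C; then 7, toluene, −40 to 0 °C
Reagents that add atoms: none
Why: C2-selective acylation of the pyrrole magnesium salt by an acid chloride (Friedel–Crafts-type acylation of a metalated pyrrole).

Step 4
Reactants: 9 1-(1H-pyrrol-2-yl)hex-5-en-1-one
Product: 10 2-(hex-5-en-1-yl)-1H-pyrrole
Conditions: NaBH4, i-PrOH, reflux
Reagents that add atoms: none
Why: Borohydride in hot 2-propanol should take the 2-acylpyrrole through carbinol and azafulvene to the 2-alkylpyrrole, and the isolated terminal alkene is inert to it.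

Step 5
Reactants: 5 (2S,4R)-4-bromo-2-(prop-2-en-1-yl)pentanoic acid; 10 2-(hex-5-en-1-yl)-1H-pyrrole
Product: 13 (2S,4R)-4-bromo-1-[5-(hex-5-en-1-yl)-1H-pyrrol-2-yl]-2-(prop-2-en-1-yl)pentan-1-one, via acid chloride 11 (not isolated), via magnesium pyrrolide 12 (not isolated)
Conditions: 5, (COCl)2, cat. DMF, CH2Cl2, 0 °C to rt, concentrate; 10, EtMgBr, Et2O, 0 °C; combine in toluene, −78 to −20 °C
Reagents that add atoms: none
Why: Acid chloride formation, then acylation of the magnesium pyrrolide at its free α-position; the low temperature and the weakly basic pyrrolide should leave the α-stereocentre and the secondary bromide untouched.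

Step 6
Reactants: 13 (2S,4R)-4-bromo-1-[5-(hex-5-en-1-yl)-1H-pyrrol-2-yl]-2-(prop-2-en-1-yl)pentan-1-one
Product: 15 (3S)-3-[(2R)-2-bromopropyl]-14-azabicyclo[9.2.1]tetradeca-1(13),11-dien-2-one, via cycloalkene 14 (not isolated)
Conditions: second-generation Grubbs catalyst (10 mol %), CH2Cl2 (1 mM), 40 °C; then H2 (5 bar), 40 °C
Reagents that add atoms: none
Why: Ring-closing metathesis of two unhindered terminal alkenes at high dilution should close the twelve-membered ansa ring (counted through nitrogen), and the ruthenium hydride formed under H2 should saturate the new alkene without touching C–Br or the acylpyrrole carbonyl.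

Step 7
Reactants: 15 (3S)-3-[(2R)-2-bromopropyl]-14-azabicyclo[9.2.1]tetradeca-1(13),11-dien-2-one
Product: 17 (3S)-3-[(2R)-2-bromopropyl]-2-methoxy-14-azabicyclo[9.2.1]tetradeca-1(13),11-diene, via carbinol 16 (not isolated)
Conditions: NaBH4, CeCl3·7H2O, MeOH/THF, −40 to −10 °C; then camphorsulfonic acid (to pH 3), −10 °C; Et3N; basic alumina
Reagents that add atoms: methanol, CO
Why: Luche reduction followed by acid-catalysed SN1 methanolysis of the pyrrol-2-yl carbinol masks C-pyr as a methyl ether before the alkoxide or alcohol can displace the bromide; both epimers at the new centre form and converge in step 9.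

Step 8
Reactants: 18 4-methoxy-1H,1'H-2,2'-bipyrrole-5-carbaldehyde
Product: 20 3-methoxy-5-(1H-pyrrol-2-yl)-1,5-dihydro-2H-pyrrol-2-one, via formate ester 19 (not isolated)
Conditions: 30% H2O2, NaHCO3, MeOH, 0 °C to rt, argon
Reagents that add atoms: hydrogen peroxide, OO
Why: Dakin oxidation: hydroperoxide adds to the formyl group, the electron-rich pyrrolyl group migrates to oxygen, and cleavage of the formate gives the 2-hydroxypyrrole, which tautomerises to the pyrrolin-2-one.

Step 9
Reactants: 17 (3S)-3-[(2R)-2-bromopropyl]-2-methoxy-14-azabicyclo[9.2.1]tetradeca-1(13),11-diene; 20 3-methoxy-5-(1H-pyrrol-2-yl)-1,5-dihydro-2H-pyrrol-2-one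
Product: 23 premarineosin A, via alkoxypyrrole ether 21 (not isolated), via azafulvenium trifluoroacetate 22 (not isolated)
Conditions: Cs2CO3, MeCN, 50 °C, argon; then CH2Cl2, CF3CO2H, −20 to 0 °C, same flask; aq. NaHCO3
Reagents that add atoms: none
Why: Proposed new method: Cs2CO3 converts lactam 20 into its aromatic 2-oxidopyrrole, whose oxygen displaces the secondary bromide of 17 by SN2 (Williamson type), so that O-ring–C-Me forms with inversion and the (R)-bromide becomes the (S)-ether 21; CF3CO2H then ionises the pyrrol-2-ylmethyl methyl ether to azafulvenium ion 22, which is attacked by the oxygen-bearing α-carbon (C-spiro) of the tethered 2-alkoxy-3-methoxypyrrole, and loss of N–H from the resulting 2H-pyrrolium ion gives the spiro N,O-ketal. The closest known reaction types are O-alkylation of phenol-like hydroxy heteroarenes with secondary halides, alkylation of pyrroles by azafulvenium ions (dipyrromethane synthesis) and dearomatising ipso-Friedel–Crafts spirocyclisation of 2,5-disubstituted pyrroles to spiro-2H-pyrroles; ipso capture at an alkoxy-bearing pyrrole carbon to give a cyclic N,O-ketal is the new element. The only ring closed is the tetrahydropyran, by 6-exo-trig attack on the exocyclic C=C of the azafulvenium ion, since closure through the methoxy-bearing or the free β-carbon of ring B would need a seven- or eight-membered ring. C-pyr should be set in a chair-like transition state with the ansa bridge at C-bridge and ring C at C-pyr trans-diequatorial (the less strained fusion of the twelve-membered loop to the chair), and C-spiro by the axial methyl at C-Me, which leaves room only for the N–H edge of ring B in the syn-axial position (N axial, anomerically favoured); the ipso step should be reversible under acid, so these two centres can settle. The step needs O- rather than C-alkylation of the ambident anion (both carbon termini of the oxidopyrrole are already substituted, and CsBr, insoluble in MeCN, should not racemise the bromide by exchange), no alkylation of ring C (its N–H lies inside the ansa loop and is far less acidic than 20) and capture of 22 before it loses the C-bridge proton (six-ring closure by a very electron-rich pyrrole).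

Compound list
1 | (5S)-5-methyloxolan-2-one [(S)-γ-valerolactone] | C[C@H]1CCC(=O)O1 | starting material
2 | 3-bromoprop-1-ene (allyl bromide) | C=CCBr | starting material
3 | lithium (5S)-5-methyl-4,5-dihydrofuran-2-olate (lithium enolate of 1, not isolated) | [Li]OC1=CC[C@H](C)O1 | intermediate
4 | (3S,5S)-5-methyl-3-(prop-2-en-1-yl)oxolan-2-one (trans lactone) | C[C@H]1C[C@H](CC=C)C(=O)O1 | intermediate
5 | (2S,4R)-4-bromo-2-(prop-2-en-1-yl)pentanoic acid | C[C@@H](Br)C[C@H](CC=C)C(O)=O | intermediate
6 | 1H-pyrrole | c1cc[nH]c1 | starting material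
7 | hex-5-enoyl chloride | C=CCCCC(Cl)=O | starting material
8 | bromo(pyrrol-1-yl)magnesium (not isolated) | Br[Mg]n1cccc1 | intermediate
9 | 1-(1H-pyrrol-2-yl)hex-5-en-1-one | O=C(CCCC=C)c1ccc[nH]1 | intermediate
10 | 2-(hex-5-en-1-yl)-1H-pyrrole | C=CCCCCc1ccc[nH]1 | intermediate
11 | (2S,4R)-4-bromo-2-(prop-2-en-1-yl)pentanoyl chloride (not isolated) | C[C@@H](Br)C[C@H](CC=C)C(Cl)=O | intermediate
12 | bromo[2-(hex-5-en-1-yl)pyrrol-1-yl]magnesium (not isolated) | C=CCCCCc1cccn1[Mg]Br | intermediate
13 | (2S,4R)-4-bromo-1-[5-(hex-5-en-1-yl)-1H-pyrrol-2-yl]-2-(prop-2-en-1-yl)pentan-1-one | C[C@@H](Br)C[C@H](CC=C)C(=O)c1ccc(CCCCC=C)[nH]1 | intermediate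
14 | (3S)-3-[(2R)-2-bromopropyl]-14-azabicyclo[9.2.1]tetradeca-1(13),5,11-trien-2-one (E/Z mixture, not isolated) | C[C@@H](Br)C[C@@H]1CC=CCCCCc2ccc([nH]2)C1=O | intermediate
15 | (3S)-3-[(2R)-2-bromopropyl]-14-azabicyclo[9.2.1]tetradeca-1(13),11-dien-2-one (macrocyclic ketopyrrole, a [9](2,5)pyrrolophane) | C[C@@H](Br)C[C@@H]1CCCCCCCc2ccc([nH]2)C1=O | intermediate
16 | (3S)-3-[(2R)-2-bromopropyl]-14-azabicyclo[9.2.1]tetradeca-1(13),11-dien-2-ol (both epimers at the carbinol carbon, not isolated) | C[C@@H](Br)C[C@@H]1CCCCCCCc2ccc([nH]2)C1O | intermediate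
17 | (3S)-3-[(2R)-2-bromopropyl]-2-methoxy-14-azabicyclo[9.2.1]tetradeca-1(13),11-diene (both epimers at the methoxy carbon) | C[C@@H](Br)C[C@@H]1CCCCCCCc2ccc([nH]2)C1OC | intermediate
18 | 4-methoxy-1H,1'H-2,2'-bipyrrole-5-carbaldehyde | COc1cc(-c2ccc[nH]2)[nH]c1C=O | starting material
19 | 4-methoxy-1H,1'H-2,2'-bipyrrol-5-yl formate (not isolated) | COc1cc(-c2ccc[nH]2)[nH]c1OC=O | intermediate
20 | 3-methoxy-5-(1H-pyrrol-2-yl)-1,5-dihydro-2H-pyrrol-2-one (racemic; lactam tautomer of 5-hydroxy-4-methoxy-2,2'-bipyrrole) | COC1=CC(c2ccc[nH]2)NC1=O | intermediate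
21 | (3S)-2-methoxy-3-[(2S)-2-{[3-methoxy-5-(1H-pyrrol-2-yl)-1H-pyrrol-2-yl]oxy}propyl]-14-azabicyclo[9.2.1]tetradeca-1(13),11-diene (not isolated) | COc1cc(-c2ccc[nH]2)[nH]c1O[C@@H](C)C[C@@H]1CCCCCCCc2ccc([nH]2)C1OC | intermediate
22 | azafulvenium trifluoroacetate formed from 21 by loss of methoxide (C-pyr is the exocyclic cationic carbon of ring C, not isolated) | COc1cc(-c2ccc[nH]2)[nH]c1O[C@@H](C)C[C@@H]1CCCCCCCC2=[NH+]C(C=C2)=C1.[O-]C(=O)C(F)(F)F | intermediate
23 | premarineosin A | COC1=CC(c2ccc[nH]2)=N[C@]12O[C@@H](C)C[C@@H]1CCCCCCCc3ccc([nH]3)[C@H]12 | target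

Total step count: 9. Longest linear sequence: 6 steps (1, 2, 5, 6, 7, 9).

Steps most likely to fail

Step 9. In the first stage the ambident oxidopyrrole may be alkylated at carbon, or the secondary bromide may be lost by E2 elimination. In the second stage the azafulvenium ion may shed the C-bridge proton (vinylpyrrole formation, epimerisation of C-bridge) or be captured from the wrong face. The fallback uses known prodiginine chemistry, sets out from 15 and 18 and returns at 23. It gives up the one-flask union and closes the ring through C-pyr–C-spiro and O-ring–C-spiro, with the oxygen carried by the side chain. Bromo ketone 15 is treated with CsOAc and 18-crown-6 in DMF (SN2, inversion) to give (2S)-1-[(3S)-2-oxo-14-azabicyclo[9.2.1]tetradeca-1(13),11-dien-3-yl]propan-2-yl acetate F1, and K2CO3 in MeOH gives the (S)-hydroxy ketone F2. Aldehyde 18 is oxidised with Ag2O and aqueous NaOH to 4-methoxy-2,2'-bipyrrole-5-carboxylic acid F3, which is protodecarboxylated in warm CF3CO2H to 4-methoxy-2,2'-bipyrrole F4. Acid-catalysed condensation of F2 with F4 (HCl, MeOH, rt) should give the meso-substituted prodiginine-type azafulvenium ion, and conjugate addition of the side-chain hydroxyl to C-spiro should then give 23.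

Step 7. The C-pyr alkoxide or alcohol may displace the neighbouring secondary bromide (tetrahydrofuran closure), or the azafulvenium ion passed through during methanolysis may lose the C-bridge proton. The fallback avoids both the free alkoxide and the cation; it sets out from 15 and returns at 22. Hydrosilylation of 15 with Et3SiH and catalytic RhCl(PPh3)3 in toluene at 60 °C should deliver the silicon–oxygen bond directly and give triethylsilyl ether F5. F5 then replaces 17 in step 9: O-alkylation with 20 (Cs2CO3, MeCN) gives the silyl ether analogue of 21, F6, and CF3CO2H ionises the silyl ether to the same azafulvenium ion 22.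

Step 8. Peroxide may over-oxidise the electron-rich bipyrrole, either at the free α-position of ring A or at the doubly activated C5–H of the product. The fallback is peroxide-free, sets out from 18 and returns at 20. The acid F3 (made from 18 with Ag2O as above) is subjected to brominative decarboxylation with NBS and NaHCO3 in aqueous THF at 0 °C to give 5-bromo-4-methoxy-2,2'-bipyrrole F7. Hydrolysis of this α-bromopyrrole in CF3CO2H/H2O (ipso protonation, addition of water, loss of HBr) should give lactam 20.

Further compounds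
F1 | step 9 | (2S)-1-[(3S)-2-oxo-14-azabicyclo[9.2.1]tetradeca-1(13),11-dien-3-yl]propan-2-yl acetate | C[C@H](OC(C)=O)C[C@@H]1CCCCCCCc2ccc([nH]2)C1=O
F2 | step 9 | (3S)-3-[(2S)-2-hydroxypropyl]-14-azabicyclo[9.2.1]tetradeca-1(13),11-dien-2-one | C[C@H](O)C[C@@H]1CCCCCCCc2ccc([nH]2)C1=O
F3 | step 9 | 4-methoxy-1H,1'H-2,2'-bipyrrole-5-carboxylic acid | COc1cc(-c2ccc[nH]2)[nH]c1C(O)=O
F4 | step 9 | 4-methoxy-1H,1'H-2,2'-bipyrrole | COc1c[nH]c(-c2ccc[nH]2)c1
F5 | step 7 | (3S)-3-[(2R)-2-bromopropyl]-2-[(triethylsilyl)oxy]-14-azabicyclo[9.2.1]tetradeca-1(13),11-diene | C[C@@H](Br)C[C@@H]1CCCCCCCc2ccc([nH]2)C1O[Si](CC)(CC)CC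
F6 | step 7 | (3S)-3-[(2S)-2-{[3-methoxy-5-(1H-pyrrol-2-yl)-1H-pyrrol-2-yl]oxy}propyl]-2-[(triethylsilyl)oxy]-14-azabicyclo[9.2.1]tetradeca-1(13),11-diene | COc1cc(-c2ccc[nH]2)[nH]c1O[C@@H](C)C[C@@H]1CCCCCCCc2ccc([nH]2)C1O[Si](CC)(CC)CC
F7 | step 8 | 5-bromo-4-methoxy-1H,1'H-2,2'-bipyrrole | COc1cc(-c2ccc[nH]2)[nH]c1Br
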